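The plan rests on one disconnection: bond C3–C3a of the dihydrofuran ring (O1, C2, C3, C3a, C7a of the furo[3,2-c]pyran-4-one core). Since C2 bears an aryl group and C3 a carbon at the carboxyl level (it becomes C6 of the hydroxypyrone), this five-membered ring can be read as a shrunken flavanone ring: a 2-aryl-2,3-dihydropyran-4-one annulated to the C3a=C7a edge of the pyrone. One oxidation with trivalent iodine shifts the pyrone carbon from the ketone carbon to the neighbouring CH2, contracts the oxygen ring from six to five members, releases the old ketone carbon as an ester and places it trans to the aryl group. The precursor is the (2R)-2-aryl-7-styryl-2,3-dihydropyrano[4,3-b]pyran-4,5-dione with four benzyl-protected phenols.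

Key step: step 4

The sense of induction of the thiourea in step 3 is not asserted. Whether the 2R series calls for its quinidine- or quinine-derived pseudoenantiomer, nothing else changes.

Numbering: the pyranopyrandiones are numbered as pyrano[4,3-b]pyrans (O1, C2, C3, C4, C4a, C5, O6, C7, C8, C8a). The furopyranones are numbered as furo[3,2-c]pyrans (O1, C2, C3, C3a, C4, O5, C6, C7, C7a). C4a of the former becomes C3a of the latter.

Design remark: all four phenols stay benzylated, the ether type already proven in the flavanone version of the key step. After the key step, no operation generates a free enolate at C3, because expulsion of O1 from such an enolate would erase both stereocentres at once.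

Step 1
Reactants: 1 dehydroacetic acid (3-acetyl-4-hydroxy-6-methyl-2H-pyran-2-one); 2 3,4-bis(benzyloxy)benzaldehyde
Product: 3 3-{(2E)-3-[3,4-bis(benzyloxy)phenyl]prop-2-enoyl}-4-hydroxy-6-methyl-2H-pyran-2-one
Conditions: 2 (1.0 equiv), piperidine (0.2 equiv), CHCl3, reflux, Dean–Stark trap
Reagents that add atoms: none
Why: The amine-catalysed Claisen–Schmidt (aldol) condensation takes place only at the acetyl CH3, the more acidic methyl group of the chelated tricarbonyl system, and loss of water gives the conjugated E enone without forming a stereocentre.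

Step 2
Reactants: 3 cinnamoyl methylpyrone from step 1; 2 3,4-bis(benzyloxy)benzaldehyde
Product: 5 3-{(2E)-3-[3,4-bis(benzyloxy)phenyl]prop-2-enoyl}-6-{(E)-2-[3,4-bis(benzyloxy)phenyl]ethenyl}-4-hydroxy-2H-pyran-2-one, via aldol adduct 4 (not isolated)
Conditions: LiN(iPr)2 (2.3 equiv), THF, −78 to −40 °C; 2 (1.1 equiv), −78 °C; AcOH; solvent switch; TsOH·H2O (0.1 equiv), toluene, 60 °C
Reagents that add atoms: none
Why: With the acetyl CH3 used up, the second equivalent of base can only deprotonate the C6 methyl group of the enolate (the dianion aldol addition known for 4-hydroxy-6-methyl-2-pyrone), and acid-catalysed E1 dehydration of the electron-rich benzylic alcohol 4 gives the E styryl group.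

Step 3
Reactants: 5 hydroxychalcone analogue from step 2
Product: 6 (2R)-2-[3,4-bis(benzyloxy)phenyl]-7-{(E)-2-[3,4-bis(benzyloxy)phenyl]ethenyl}-2,3-dihydro-4H,5H-pyrano[4,3-b]pyran-4,5-dione
Conditions: thiourea from 9-amino-9-deoxy-epi-quinidine or 9-amino-9-deoxy-epi-quinine and 3,5-(CF3)2C6H3NCS (10 mol %, the appropriate pseudoenantiomer for the 2R product), 4 Å MS, toluene, −20 °C; short silica plug; recrystallisation
Reagents that add atoms: none
Why: This is an enantioselective intramolecular oxa-Michael addition (6-endo-trig, the chalcone-to-flavanone cyclisation, known in racemic form for 3-alkenoyl-4-hydroxy-2-pyrones) in which the quinuclidine nitrogen takes up the acidic 4-OH proton, the thiourea binds the enone oxygen, and the chiral ion pair lets O4 reach only one face of the β-carbon, setting C2 as R.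

Step 4
Reactants: 6 (2R)-pyranopyrandione from step 3
Product: 9 methyl (2R,3R)-2-[3,4-bis(benzyloxy)phenyl]-6-{(E)-2-[3,4-bis(benzyloxy)phenyl]ethenyl}-4-oxo-2,3-dihydro-4H-furo[3,2-c]pyran-3-carboxylate (2,3-trans), via methyl enol ether 7 (not isolated), via iodanyl ketal 8 (not isolated)
Conditions: PhI(OAc)2 (1.05 equiv), HC(OMe)3/CH2Cl2, 0 °C; then H2SO4 (0.2 equiv), 0 °C to rt, short run; aq NaHCO3
Reagents that add atoms: trimethyl orthoformate, COC(OC)OC
Why: Proposed new method: acid and orthoformate convert the C4 ketone of 6 into enol ether 7, PhI(OAc)2 attacks its C3 on the face away from the pseudo-equatorial C2 aryl group and methanol caps C4, so that in ketal 8 the equatorial C3–I bond lies antiperiplanar to C4–C4a; C4a, the α-carbon of the vinylogous ester O1–C8a=C4a–C5=O and hence its nucleophilic enol-ether carbon, then shifts from C4 to C3 as PhI leaves, and the dimethoxycarbenium ion left behind collapses to CO2Me. The closest known reaction is the PhI(OAc)2 or Tl(NO3)3 ring contraction of flavanones and chroman-4-ones to trans-2-aryl-2,3-dihydrobenzofuran-3-carboxylates, in which a benzene carbon migrates; a 2-pyrone carbon that also carries a lactone carbonyl has not been tried in this role. The dihydrofuran ring is therefore closed not by cyclisation but by a 1,2-shift that makes C3–C3a and cuts the six-membered ring down to five. The new centre C3 is controlled by C2: iodine enters trans to the aryl group, the shift inverts C3, and the ester ends up trans to the aryl group (2R,3R), while the bonds C2–O1 and C2–C3 are never broken. The step needs chemoselectivity for the enol ether over the styryl double bond, the catechol ethers and the C2 aryl group as a rival migrating group: 7 is by far the most electron-rich π bond, the styryl bond is drained by the pyrone, only 1.05 equiv of oxidant is present, and the equatorial iodane is aligned with C4–C4a and not with C2–aryl. Having the oxidant in the flask before the acid, a low temperature and a short run keep acid-induced opening of C2–O1, and with it racemisation, to a minimum.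

Step 5
Reactants: 9 trans methyl ester from step 4
Product: 10 (2R,3R)-2-[3,4-bis(benzyloxy)phenyl]-6-{(E)-2-[3,4-bis(benzyloxy)phenyl]ethenyl}-4-oxo-2,3-dihydro-4H-furo[3,2-c]pyran-3-carboxylic acid
Conditions: Me3SnOH (6 equiv), ClCH2CH2Cl, 70 °C; 1 M HCl wash
Reagents that add atoms: trimethyltin hydroxide, C[Sn](C)(C)O
Why: Methyl ester hydrolysis with Me3SnOH runs close to neutrality, which matters here because hydroxide would open the 2-pyrone and an ester enolate at C3 could expel O1 (E1cB) and destroy both stereocentres.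

Step 6
Reactants: 10 acid from step 5; 11 1-methoxy-1,3-bis(trimethylsilyloxy)buta-1,3-diene
Product: 13 methyl 5-[(2R,3R)-2-[3,4-bis(benzyloxy)phenyl]-6-{(E)-2-[3,4-bis(benzyloxy)phenyl]ethenyl}-4-oxo-2,3-dihydro-4H-furo[3,2-c]pyran-3-yl]-3,5-dioxopentanoate, via acid chloride 12 (not isolated)
Conditions: (COCl)2 (1.5 equiv), DMF (cat.), CH2Cl2, 0 °C to rt, evaporate; 11 (2 equiv), CH2Cl2, −78 °C to rt; dilute HCl work-up
Reagents that add atoms: none
Why: Vilsmeier-type chlorination without amine base avoids ketene formation, and the uncatalysed γ-acylation of the bis-silyl dienol ether of methyl acetoacetate (a masked acetoacetate dianion) by an acid chloride gives the 3,5-dioxo ester under non-basic conditions that leave C2 and C3 alone.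

Step 7
Reactants: 13 dioxo ester from step 6
Product: 14 6-[(2R,3R)-2-[3,4-bis(benzyloxy)phenyl]-6-{(E)-2-[3,4-bis(benzyloxy)phenyl]ethenyl}-4-oxo-2,3-dihydro-4H-furo[3,2-c]pyran-3-yl]-4-hydroxy-2H-pyran-2-one
Conditions: DBU (1.5 equiv), toluene, 0 °C to rt; 1 M HCl
Reagents that add atoms: none
Why: In this DBU-induced lactonisation of a 3,5-dioxo ester (6-exo-trig attack of the C5 enolate oxygen on the ester, then tautomerisation to the 4-hydroxy-2-pyrone), the dicarbonyl unit is deprotonated first, and this negative charge shields the neighbouring C3–H from removal.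

Step 8
Reactants: 14 tetrabenzyl ether from step 7
Product: 15 6-[(2R,3R)-2-(3,4-dihydroxyphenyl)-6-[(E)-2-(3,4-dihydroxyphenyl)ethenyl]-4-oxo-2,3-dihydro-4H-furo[3,2-c]pyran-3-yl]-4-hydroxy-2H-pyran-2-one (target CNP0229149.3)
Conditions: BCl3 (10 equiv), C6HMe5 (15 equiv), CH2Cl2, −78 °C; MeOH quench
Reagents that add atoms: none
Why: Lewis-acid debenzylation of aryl benzyl ethers with BCl3 and pentamethylbenzene as a non-basic benzyl-cation trap works at −78 °C and spares the styryl double bond (which hydrogenolysis would saturate), both pyrones and the stereocentres, and should C2–O1 ionise transiently, the intact C3 centre steers re-closure to the same trans isomer.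

Compound list
1 | dehydroacetic acid (3-acetyl-4-hydroxy-6-methyl-2H-pyran-2-one) | CC(=O)c1c(O)cc(C)oc1=O | starting material
2 | 3,4-bis(benzyloxy)benzaldehyde | O=Cc1ccc(OCc2ccccc2)c(OCc2ccccc2)c1 | starting material
3 | 3-{(2E)-3-[3,4-bis(benzyloxy)phenyl]prop-2-enoyl}-4-hydroxy-6-methyl-2H-pyran-2-one | Cc1cc(O)c(C(=O)/C=C/c2ccc(OCc3ccccc3)c(OCc3ccccc3)c2)c(=O)o1 | intermediate
4 | aldol adduct, racemic at the carbinol carbon, not isolated: 3-{(2E)-3-[3,4-bis(benzyloxy)phenyl]prop-2-enoyl}-6-{2-[3,4-bis(benzyloxy)phenyl]-2-hydroxyethyl}-4-hydroxy-2H-pyran-2-one | O=C(/C=C/c1ccc(OCc2ccccc2)c(OCc2ccccc2)c1)c1c(O)cc(CC(O)c2ccc(OCc3ccccc3)c(OCc3ccccc3)c2)oc1=O | intermediate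
5 | 3-{(2E)-3-[3,4-bis(benzyloxy)phenyl]prop-2-enoyl}-6-{(E)-2-[3,4-bis(benzyloxy)phenyl]ethenyl}-4-hydroxy-2H-pyran-2-one | O=C(/C=C/c1ccc(OCc2ccccc2)c(OCc2ccccc2)c1)c1c(O)cc(/C=C/c2ccc(OCc3ccccc3)c(OCc3ccccc3)c2)oc1=O | intermediate
6 | (2R)-2-[3,4-bis(benzyloxy)phenyl]-7-{(E)-2-[3,4-bis(benzyloxy)phenyl]ethenyl}-2,3-dihydro-4H,5H-pyrano[4,3-b]pyran-4,5-dione | O=C1C[C@H](c2ccc(OCc3ccccc3)c(OCc3ccccc3)c2)Oc2cc(/C=C/c3ccc(OCc4ccccc4)c(OCc4ccccc4)c3)oc(=O)c12 | intermediate
7 | methyl enol ether, not isolated: (2R)-2-[3,4-bis(benzyloxy)phenyl]-7-{(E)-2-[3,4-bis(benzyloxy)phenyl]ethenyl}-4-methoxy-2H,5H-pyrano[4,3-b]pyran-5-one | COC1=C[C@H](c2ccc(OCc3ccccc3)c(OCc3ccccc3)c2)Oc2cc(/C=C/c3ccc(OCc4ccccc4)c(OCc4ccccc4)c3)oc(=O)c12 | intermediate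
8 | iodanyl ketal, not isolated, iodine trans to the C2 aryl group (descriptors differ from 6 only because iodine changes the CIP ranks): (2S,3S)-3-[acetoxy(phenyl)-λ3-iodanyl]-2-[3,4-bis(benzyloxy)phenyl]-7-{(E)-2-[3,4-bis(benzyloxy)phenyl]ethenyl}-4,4-dimethoxy-3,4-dihydro-2H,5H-pyrano[4,3-b]pyran-5-one | COC1(OC)[C@@H](I(OC(C)=O)c2ccccc2)[C@H](c2ccc(OCc3ccccc3)c(OCc3ccccc3)c2)Oc2cc(/C=C/c3ccc(OCc4ccccc4)c(OCc4ccccc4)c3)oc(=O)c12 | intermediate
9 | methyl (2R,3R)-2-[3,4-bis(benzyloxy)phenyl]-6-{(E)-2-[3,4-bis(benzyloxy)phenyl]ethenyl}-4-oxo-2,3-dihydro-4H-furo[3,2-c]pyran-3-carboxylate (trans) | COC(=O)[C@@H]1c2c(cc(/C=C/c3ccc(OCc4ccccc4)c(OCc4ccccc4)c3)oc2=O)O[C@H]1c1ccc(OCc2ccccc2)c(OCc2ccccc2)c1 | intermediate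
10 | (2R,3R)-2-[3,4-bis(benzyloxy)phenyl]-6-{(E)-2-[3,4-bis(benzyloxy)phenyl]ethenyl}-4-oxo-2,3-dihydro-4H-furo[3,2-c]pyran-3-carboxylic acid | O=C(O)[C@@H]1c2c(cc(/C=C/c3ccc(OCc4ccccc4)c(OCc4ccccc4)c3)oc2=O)O[C@H]1c1ccc(OCc2ccccc2)c(OCc2ccccc2)c1 | intermediate
11 | 1-methoxy-1,3-bis(trimethylsilyloxy)buta-1,3-diene | COC(O[Si](C)(C)C)=CC(=C)O[Si](C)(C)C | starting material
12 | acid chloride, not isolated: (2R,3R)-2-[3,4-bis(benzyloxy)phenyl]-6-{(E)-2-[3,4-bis(benzyloxy)phenyl]ethenyl}-4-oxo-2,3-dihydro-4H-furo[3,2-c]pyran-3-carbonyl chloride | O=C(Cl)[C@@H]1c2c(cc(/C=C/c3ccc(OCc4ccccc4)c(OCc4ccccc4)c3)oc2=O)O[C@H]1c1ccc(OCc2ccccc2)c(OCc2ccccc2)c1 | intermediate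
13 | methyl 5-[(2R,3R)-2-[3,4-bis(benzyloxy)phenyl]-6-{(E)-2-[3,4-bis(benzyloxy)phenyl]ethenyl}-4-oxo-2,3-dihydro-4H-furo[3,2-c]pyran-3-yl]-3,5-dioxopentanoate | COC(=O)CC(=O)CC(=O)[C@@H]1c2c(cc(/C=C/c3ccc(OCc4ccccc4)c(OCc4ccccc4)c3)oc2=O)O[C@H]1c1ccc(OCc2ccccc2)c(OCc2ccccc2)c1 | intermediate
14 | 6-[(2R,3R)-2-[3,4-bis(benzyloxy)phenyl]-6-{(E)-2-[3,4-bis(benzyloxy)phenyl]ethenyl}-4-oxo-2,3-dihydro-4H-furo[3,2-c]pyran-3-yl]-4-hydroxy-2H-pyran-2-one | O=c1cc(O)cc([C@@H]2c3c(cc(/C=C/c4ccc(OCc5ccccc5)c(OCc5ccccc5)c4)oc3=O)O[C@H]2c2ccc(OCc3ccccc3)c(OCc3ccccc3)c2)o1 | intermediate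
15 | 6-[(2R,3R)-2-(3,4-dihydroxyphenyl)-6-[(E)-2-(3,4-dihydroxyphenyl)ethenyl]-4-oxo-2,3-dihydro-4H-furo[3,2-c]pyran-3-yl]-4-hydroxy-2H-pyran-2-one | O=c1cc(O)cc([C@@H]2c3c(cc(/C=C/c4ccc(O)c(O)c4)oc3=O)O[C@H]2c2ccc(O)c(O)c2)o1 | target

Total step count: 8. Longest linear sequence: 8 steps (1 to 15).

Steps most likely to fail

Step 4 (Proposed new method).
- What may go wrong: the lactone carbonyl on C4a may slow its migration so much that the iodane decays by other channels. These are dehydrogenation across C2–C3, substitution by methanol at C3, and migration of the C2 aryl group. The oxidant may also attack the styryl double bond, or acid may open C2–O1 and erode the configuration.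
- Fallback (known chemistry, from 2 back to 14): the dianion of commercial 4-hydroxy-6-methyl-2H-pyran-2-one (LiN(iPr)2, THF, −78 °C) is added to 2 to give the aldol adduct 6-{2-[3,4-bis(benzyloxy)phenyl]-2-hydroxyethyl}-4-hydroxy-2H-pyran-2-one F1. TsOH·H2O in warm toluene dehydrates it to 6-[(E)-3,4-bis(benzyloxy)styryl]-4-hydroxy-2H-pyran-2-one F2. Mn(OAc)3·2H2O in AcOH then joins two molecules of F2 in an oxidative radical [3+2] annulation of the kind known for 4-hydroxy-2-pyrones and styrenes. The C3 radical of one pyrone adds to the styryl carbon next to the other pyrone, the benzylic radical is oxidised to the cation, and the 4-oxygen closes the trans dihydrofuran, giving racemic trans-14 F3. Preparative HPLC on a chiral stationary phase separates the enantiomers. The 2R,3R component is 14, which goes on to step 8.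

Step 3.
- What may go wrong: the closure is reversible and the chelated open-chain enol may be the more stable partner, so conversion may stall. Ring opening and re-closure during the run would also wear down the facial selectivity.
- Fallback (from 5 back to 6): C2 is set by C–B bond formation, and the ring is closed by substitution at the pyrone C4 instead of by conjugate addition. Compound 5 is O-methylated (Me2SO4, K2CO3, acetone) to 3-{(2E)-3-[3,4-bis(benzyloxy)phenyl]prop-2-enoyl}-6-[(E)-3,4-bis(benzyloxy)styryl]-4-methoxy-2H-pyran-2-one F4.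
- Asymmetric conjugate borylation of the chalcone-type enone follows. It uses CuCl, NaOtBu, the ligand (S)-1-[(R)-2-(diphenylphosphino)ferrocenyl]ethyldicyclohexylphosphine or its enantiomer (as needed for the R product), bis(pinacolato)diboron and MeOH in THF. This gives the (3R)-β-boryl ketone F5.
- NaBO3·4H2O oxidises the C–B bond with retention to the (3R)-β-hydroxy ketone F6. Its hydroxyl group displaces methanol at C4 by addition–elimination (PPTS, toluene, 40 °C). This closure is irreversible and does not touch the C–O bond of the stereocentre, and it gives 6.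

Step 2.
- What may go wrong: the dianion may be poorly soluble, or its C6 carbanion may add in Michael fashion to the enone of a second molecule, so that oligomerisation competes with the aldol addition.
- Fallback (from 2 back to 5, replacing steps 1 and 2): 5 is built from two identical halves. The lithium dienolate of commercial 2,2,6-trimethyl-4H-1,3-dioxin-4-one (LiN(iPr)2, THF, −78 °C) adds through its γ-carbon to 2 to give 6-{2-[3,4-bis(benzyloxy)phenyl]-2-hydroxyethyl}-2,2-dimethyl-4H-1,3-dioxin-4-one F7. PPTS in warm toluene dehydrates it to 6-[(E)-3,4-bis(benzyloxy)styryl]-2,2-dimethyl-4H-1,3-dioxin-4-one F8. Heating concentrated F8 in toluene at 110 °C without any trap expels acetone. The transient acylketene (4E)-5-[3,4-bis(benzyloxy)phenyl]penta-1,4-diene-1,3-dione F9 then dimerises by [4+2] cycloaddition, in the way acetylketene gives dehydroacetic acid, to 5.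

Further compounds
F1 | step 4 | 6-{2-[3,4-bis(benzyloxy)phenyl]-2-hydroxyethyl}-4-hydroxy-2H-pyran-2-one (racemic) | O=c1cc(O)cc(CC(O)c2ccc(OCc3ccccc3)c(OCc3ccccc3)c2)o1
F2 | step 4 | 6-[(E)-3,4-bis(benzyloxy)styryl]-4-hydroxy-2H-pyran-2-one | O=c1cc(O)cc(/C=C/c2ccc(OCc3ccccc3)c(OCc3ccccc3)c2)o1
F3 | step 4 | racemic trans-14 (both enantiomers written out) | O=c1cc(O)cc([C@@H]2c3c(cc(/C=C/c4ccc(OCc5ccccc5)c(OCc5ccccc5)c4)oc3=O)O[C@H]2c2ccc(OCc3ccccc3)c(OCc3ccccc3)c2)o1.O=c1cc(O)cc([C@H]2c3c(cc(/C=C/c4ccc(OCc5ccccc5)c(OCc5ccccc5)c4)oc3=O)O[C@@H]2c2ccc(OCc3ccccc3)c(OCc3ccccc3)c2)o1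
F4 | step 3 | 3-{(2E)-3-[3,4-bis(benzyloxy)phenyl]prop-2-enoyl}-6-[(E)-3,4-bis(benzyloxy)styryl]-4-methoxy-2H-pyran-2-one | COc1cc(/C=C/c2ccc(OCc3ccccc3)c(OCc3ccccc3)c2)oc(=O)c1C(=O)/C=C/c1ccc(OCc2ccccc2)c(OCc2ccccc2)c1
F5 | step 3 | 3-{(3R)-3-[3,4-bis(benzyloxy)phenyl]-3-(4,4,5,5-tetramethyl-1,3,2-dioxaborolan-2-yl)propanoyl}-6-[(E)-3,4-bis(benzyloxy)styryl]-4-methoxy-2H-pyran-2-one | COc1cc(/C=C/c2ccc(OCc3ccccc3)c(OCc3ccccc3)c2)oc(=O)c1C(=O)C[C@@H](B1OC(C)(C)C(C)(C)O1)c1ccc(OCc2ccccc2)c(OCc2ccccc2)c1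
F6 | step 3 | 3-{(3R)-3-[3,4-bis(benzyloxy)phenyl]-3-hydroxypropanoyl}-6-[(E)-3,4-bis(benzyloxy)styryl]-4-methoxy-2H-pyran-2-one | COc1cc(/C=C/c2ccc(OCc3ccccc3)c(OCc3ccccc3)c2)oc(=O)c1C(=O)C[C@@H](O)c1ccc(OCc2ccccc2)c(OCc2ccccc2)c1
F7 | step 2 | 6-{2-[3,4-bis(benzyloxy)phenyl]-2-hydroxyethyl}-2,2-dimethyl-4H-1,3-dioxin-4-one (racemic) | CC1(C)OC(=O)C=C(CC(O)c2ccc(OCc3ccccc3)c(OCc3ccccc3)c2)O1
F8 | step 2 | 6-[(E)-3,4-bis(benzyloxy)styryl]-2,2-dimethyl-4H-1,3-dioxin-4-one | CC1(C)OC(=O)C=C(/C=C/c2ccc(OCc3ccccc3)c(OCc3ccccc3)c2)O1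
F9 | step 2 | (4E)-5-[3,4-bis(benzyloxy)phenyl]penta-1,4-diene-1,3-dione (transient acylketene) | O=C=CC(=O)/C=C/c1ccc(OCc2ccccc2)c(OCc2ccccc2)c1
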